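**Retrosynthetic overview**
- Target 9 is cut at the two CH2–C(filicinic) bonds: two molecules of butyrylfilicinic acid 4 add as C‑nucleophiles to a central bis‑electrophile unmasked from bis(methylsulfanylmethyl) ketone 7.
- Key disconnection, the two aryl–CH2 bonds of 7: butyrylphloroglucinol 3 plus dimethyl sulfide. The phenol is O‑bound to sulfonium, so its ortho carbon becomes the electrophilic end (enolonium‑type aryloxysulfonium). The one‑carbon unit arrives as a sulfur‑ylide carbanion, the reverse of formaldehyde, so two normally nucleophilic carbons are joined by a [2,3] shift.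
- 4 comes from 3 by dearomatising gem‑dimethylation; 3 comes from phloroglucinol 1 and butanoyl chloride 2.
- Ring order: no ring is built from acyclic material. All three carbocycles are phloroglucinol rings; the two outer ones are converted to the gem‑dimethyl cyclohexadienone (filicinic) rings first, and the aromatic central ring is joined to them last.

Assumption: the target (filixic acid BBB) has no stereocentre and is achiral, so no stereocontrol is needed; enol tautomers are drawn as in the given SMILES.

**Step 1**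
Reactants: 1 phloroglucinol; 2 butanoyl chloride
Product: 3 1-(2,4,6-trihydroxyphenyl)butan-1-one (butyrylphloroglucinol)
Conditions: AlCl3 (4 equiv), PhNO2–CH2Cl2, 0 °C → 60 °C; aq. HCl
Reagents that add atoms: none
Why: Friedel–Crafts C‑acylation of the very electron‑rich triol stops at the mono‑ketone with one equivalent of acid chloride because the chelated acyl group deactivates the ring; no stereocentre is formed.

**Step 2**
Reactants: 3 1-(2,4,6-trihydroxyphenyl)butan-1-one
Product: 4 2-butanoyl-3,5-dihydroxy-4,4-dimethylcyclohexa-2,5-dien-1-one (butyrylfilicinic acid)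
Conditions: NaOMe (4 equiv), MeI (2.5 equiv), MeOH, 0 °C → rt; aq. HCl
Reagents that add atoms: iodomethane, CI
Why: Dearomatising gem‑dimethylation of an acylphloroglucinol: the ambident phenoxide is C‑methylated twice at the same free ring carbon in methanol, the second alkylation giving the cross‑conjugated triketone enol; no stereocentre is formed.

**Step 3 (key step)**
Reactants: 3 1-(2,4,6-trihydroxyphenyl)butan-1-one
Product: 7 1-[2,4,6-trihydroxy-3,5-bis(methylsulfanylmethyl)phenyl]butan-1-one, via aryloxysulfonium chloride 5 (not isolated), via mono(methylsulfanylmethyl) ketone 6 (not isolated)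
Conditions: Me2S (2.6 equiv), NCS (2.3 equiv), CH2Cl2, −25 °C; 3 in THF, −40 °C; Et3N (2.5 equiv), −40 °C → rt
Reagents that add atoms: dimethyl sulfide, CSC
Why: Gassman‑type ortho‑alkylation of a phenol (sulfonium‑ylide [2,3]‑sigmatropic rearrangement): the Corey–Kim salt binds the phenol oxygen as an aryloxysulfonium, which makes the free ortho carbons C3/C5 electrophilic, Et3N forms the S‑ylide whose carbanion carbon bonds to the ortho carbon as the O–S bond breaks, tautomerisation restores the arene, and the sequence repeats at the second free position; no stereocentre is formed.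

**Step 4**
Reactants: 7 1-[2,4,6-trihydroxy-3,5-bis(methylsulfanylmethyl)phenyl]butan-1-one; 4 2-butanoyl-3,5-dihydroxy-4,4-dimethylcyclohexa-2,5-dien-1-one (2.2 equiv)
Product: 9 filixic acid BBB = 1-[3,5-bis[(5-butanoyl-2,4-dihydroxy-3,3-dimethyl-6-oxocyclohexa-1,4-dien-1-yl)methyl]-2,4,6-trihydroxyphenyl]butan-1-one (the target), via bis-sulfonium triflate 8 (not isolated)
Conditions: MeOTf (2.1 equiv), CH2Cl2, 0 °C → rt; then 4 (2.2 equiv), NaOAc (5 equiv), MeCN, rt
Reagents that add atoms: none
Why: Chemoselective S‑methylation turns each sulfide into a dimethylsulfonium leaving group, and acetate then triggers 1,4‑elimination of dimethyl sulfide from the ortho‑hydroxybenzyl sulfonium and Michael addition of the only free ring carbon (C6) of the enolate of 4, the same elimination–addition used with Mannich‑base methiodides for methylene‑bridged acylphloroglucinols; no stereocentre is formed.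

**Compound list**
1 | phloroglucinol (benzene-1,3,5-triol), achiral | Oc1cc(O)cc(O)c1 | starting material
2 | butanoyl chloride, achiral | CCCC(Cl)=O | starting material
3 | 1-(2,4,6-trihydroxyphenyl)butan-1-one (butyrylphloroglucinol), achiral | CCCC(=O)c1c(O)cc(O)cc1O | intermediate
4 | 2-butanoyl-3,5-dihydroxy-4,4-dimethylcyclohexa-2,5-dien-1-one (butyrylfilicinic acid), achiral | CCCC(=O)C1=C(O)C(C)(C)C(O)=CC1=O | intermediate
5 | (4-butanoyl-3,5-dihydroxyphenoxy)dimethylsulfonium chloride, achiral | CCCC(=O)c1c(O)cc(O[S+](C)C)cc1O.[Cl-] | intermediate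
6 | 1-[2,4,6-trihydroxy-3-(methylsulfanylmethyl)phenyl]butan-1-one, achiral | CCCC(=O)c1c(O)cc(O)c(CSC)c1O | intermediate
7 | 1-[2,4,6-trihydroxy-3,5-bis(methylsulfanylmethyl)phenyl]butan-1-one, achiral | CCCC(=O)c1c(O)c(CSC)c(O)c(CSC)c1O | intermediate
8 | [(5-butanoyl-2,4,6-trihydroxy-1,3-phenylene)bis(methylene)]bis(dimethylsulfonium) bis(trifluoromethanesulfonate), achiral | CCCC(=O)c1c(O)c(C[S+](C)C)c(O)c(C[S+](C)C)c1O.[O-]S(=O)(=O)C(F)(F)F.[O-]S(=O)(=O)C(F)(F)F | intermediate
9 | filixic acid BBB, 1-[3,5-bis[(5-butanoyl-2,4-dihydroxy-3,3-dimethyl-6-oxocyclohexa-1,4-dien-1-yl)methyl]-2,4,6-trihydroxyphenyl]butan-1-one, achiral | CCCC(=O)C1=C(O)C(C)(C)C(O)=C(Cc2c(O)c(CC3=C(O)C(C)(C)C(O)=C(C(=O)CCC)C3=O)c(O)c(C(=O)CCC)c2O)C1=O | target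

**Totals**
Total step count: 4. Longest linear sequence: 3 steps (1 → 3 → 7 → 9, or 1 → 3 → 4 → 9).

**Steps most likely to fail, with fallbacks**

Step 3 (key step). The twofold ylide rearrangement has not been run on a free acylphloroglucinol. The unstabilised methyl ylide may fragment to aryl methylthiomethyl ethers, and the chlorosulfonium may attack the ring carbon. The fallback sets out from 3 and uses the sulfur‑stabilised ylide of a formyl‑anion equivalent. 1,3‑Dithiane/NCS (CH2Cl2, −70 °C), then 3 and Et3N, gives by the same O‑sulfonium/[2,3] shift 1-[3,5-bis(1,3-dithian-2-yl)-2,4,6-trihydroxyphenyl]butan-1-one F1. HgO/BF3·OEt2 in aqueous THF unmasks 5-butanoyl-2,4,6-trihydroxybenzene-1,3-dicarbaldehyde F2. F2 is condensed with 4 (2 equiv) and reduced in the same flask (L‑proline cat., Hantzsch ester, CH2Cl2, rt; Knoevenagel condensation then conjugate transfer hydrogenation) through the bis‑alkylidene 1-[3,5-bis[(3-butanoyl-4-hydroxy-5,5-dimethyl-2,6-dioxocyclohex-3-en-1-ylidene)methyl]-2,4,6-trihydroxyphenyl]butan-1-one F3. It comes back to the route at 9.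

Step 4. The unmasked quinone methide may dimerise or be O‑alkylated, and base can scramble methylene bridges (formation of the symmetrical bis‑filicinic dimer). The fallback sets out from 7 and avoids free quinone methides. NCS (2 equiv, CH2Cl2, 0 °C) chlorinates both sulfides alpha to sulfur to give 1-[3,5-bis[chloro(methylsulfanyl)methyl]-2,4,6-trihydroxyphenyl]butan-1-one F4. Aqueous hydrolysis of F4 gives the dialdehyde 5-butanoyl-2,4,6-trihydroxybenzene-1,3-dicarbaldehyde F2. F2 is joined to 4 by the same reductive Knoevenagel alkylation through the bis‑alkylidene F3 and comes back to the route at 9.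

Step 2. Methylation can give mixtures: mono‑methyl, 3,5‑dimethyl aromatic and over‑methylated products. The fallback sets out from 3 and blocks the second ring position. A second Friedel–Crafts acylation with 2 (AlCl3, PhNO2) gives 1,1'-(2,4,6-trihydroxy-1,3-phenylene)dibutan-1-one F5. F5 has a single free ring carbon, so MeI/NaOMe can only gem‑dimethylate there, giving 2,4-dibutanoyl-3,5-dihydroxy-6,6-dimethylcyclohexa-2,4-dien-1-one F6. Warming F6 in about 85% H2SO4 (80 °C) removes one acyl group by retro‑Friedel–Crafts cleavage and comes back to the route at 4.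

**Further compounds**
F1 | step 3 | 1-[3,5-bis(1,3-dithian-2-yl)-2,4,6-trihydroxyphenyl]butan-1-one | CCCC(=O)c1c(O)c(C2SCCCS2)c(O)c(C2SCCCS2)c1O
F2 | step 3 | 5-butanoyl-2,4,6-trihydroxybenzene-1,3-dicarbaldehyde | CCCC(=O)c1c(O)c(C=O)c(O)c(C=O)c1O
F3 | step 3 | 1-[3,5-bis[(3-butanoyl-4-hydroxy-5,5-dimethyl-2,6-dioxocyclohex-3-en-1-ylidene)methyl]-2,4,6-trihydroxyphenyl]butan-1-one | CCCC(=O)c1c(O)c(C=C2C(=O)C(C(=O)CCC)=C(O)C(C)(C)C2=O)c(O)c(C=C2C(=O)C(C(=O)CCC)=C(O)C(C)(C)C2=O)c1O
F4 | step 4 | 1-[3,5-bis[chloro(methylsulfanyl)methyl]-2,4,6-trihydroxyphenyl]butan-1-one (mixture of stereoisomers) | CCCC(=O)c1c(O)c(C(Cl)SC)c(O)c(C(Cl)SC)c1O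
F5 | step 2 | 1,1'-(2,4,6-trihydroxy-1,3-phenylene)dibutan-1-one | CCCC(=O)c1c(O)cc(O)c(C(=O)CCC)c1O
F6 | step 2 | 2,4-dibutanoyl-3,5-dihydroxy-6,6-dimethylcyclohexa-2,4-dien-1-one | CCCC(=O)C1=C(O)C(C(=O)CCC)=C(O)C(C)(C)C1=O
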